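## The problem

Target 23 (CNP0305015.0) is a biaryl of two catechol rings, each carrying a chain of eight methylenes that ends in a 2,6-dihydroxyphenyl ketone. Formally it is a dimer of one catechol ketone, but the halves are joined unsymmetrically. Ring A is bonded through the carbon next to a hydroxyl (C1', hydroxyls on C2' and C3', chain on C5'). Ring B is bonded through the carbon next to its chain (C1, chain on C2, hydroxyls on C4 and C5). An oxidative phenol coupling of the monomer would have to pair an ortho position of one unit with a para position of the other, and nothing in the monomer directs that. There is no stereocenter, and the biaryl axis, flanked only by one hydroxyl and one methylene, rotates freely, so nothing has to be controlled stereochemically and no element can control another; the task is regiochemistry and convergence. Both ketones sit on C2 of a resorcinol unit, between the hydroxyls, a position electrophilic acylation does not reach. Eight phenols, four of them in two air- and base-sensitive catechols, must stay masked to the end, and the masks must survive organomagnesium and organolithium reagents. The feature that opens the key step lies on ring A: the oxygen-bearing C3', the hydroxyl-bearing C2' and the aryl-bearing C1' are contiguous, which is the pattern left when a carbon nucleophile and then an oxygen electrophile add across an aryne C1'–C2' with a methoxyl on C3'. 5-Iodovanillin 1 carries iodine, hydroxyl and methoxyl on exactly these carbons and its formyl group on C5', where the chain belongs.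

## Retrosynthesis

**23 from 22.** The eight phenolic O–H bonds are traced back to O–methyl bonds, giving the octamethyl ether 22. Methyl ethers are already present in 1, 4 and 20 and are the one phenol mask that tolerates every reagent class used below. The price is a single exhaustive ether cleavage with a boron trihalide at the end, which must leave the two aryl ketones and the freed catechols intact.

**22 from 19 and 21.** Both aryl–carbonyl bonds are cut. Friedel–Crafts acylation of 20 would go to C4, whereas directed lithiation of 20 gives 21, metalated at C2 between the two methoxyls. The acyl partner is the bis(N-methoxy-N-methylamide) 19, whose chelated adduct stops at the ketone. This removes both terminal rings in one operation and leaves a biaryl with two identical chains. The forward reaction must add a hindered aryllithium twice without enolizing the amide.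

**19 from 18, 17, 13 and 15.** Amide formation and alkene hydrogenation are unwound to the bis(alkenoic acid) 17, and its two C=C bonds, between the benzylic carbon and C8 of each chain, are cut by a twofold Wittig disconnection. The neighbouring cut, sp2–sp3 cross-coupling of a biaryl dihalide with an alkylmetal, would need two extra halogens and a functionalized alkylboron or alkylzinc reagent. The Wittig cut instead uses formyl groups that both aromatic starting materials already have, and it builds both chains at once with one phosphonium salt, 15, from 14. Precursor 13 is a plain biaryl dialdehyde. Alkene geometry is irrelevant, but the hindered ring B aldehyde must also react.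

**13 from 11 (through 12).** Methylation of the one free hydroxyl and hydrolysis of the two acetals are unwound. The hydroxyl of 11 must be capped, because its phenoxide would deactivate the para aldehyde towards the ylide and quench the organolithium later. Both operations are ordinary, so they are joined in one step.

**11 from 3 and 6 (through 7–10).** The biaryl C–C bond and the adjacent C2'–OH bond of ring A are cut together, which leads to the 3-methoxyaryne 8, the ring B nucleophile 6 and an oxygen electrophile.
- Compared with oxidative coupling, this cut fixes which carbon of each ring is joined.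
- The closest neighbour is a palladium cross-coupling at the same carbon of 1, which forms only the C–C bond. The aryne cut needs no catalyst and no separately prepared boron reagent; it takes ring B as the Grignard reagent straight from its bromide, and it uses the hydroxyl of 1 first as the leaving group and then restores it. The cross-coupling is sound and is kept as the reserve route.
- The precursors are two monocyclic benzaldehyde derivatives.
- The forward reaction must add regioselectively to an unsymmetrical aryne and then carry the resulting aryl–magnesium bond through to oxygen, with both aldehydes masked as dioxolanes.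

**3 from 2 and 1; 6 from 5 and 4.** Only functional-group changes remain. Aryne precursor 3 comes from 1 by triflation and then acetalization. The order matters: the acetal of a free para-hydroxybenzaldehyde forms poorly and is acid-labile, whereas the electron-poor triflate 2 acetalizes cleanly. Grignard reagent 6 comes from 4 by acetalization to 5 and magnesium insertion.

## Roads not taken

**Alternative 1:** The cut is at the two carbonyl–CH2 bonds. In the forward step the terminal alkenes of the biaryl diene A1 would each take up one molecule of 2-hydroxy-6-methoxybenzaldehyde A2 by hydroacylation under monovalent rhodium catalysis, the phenol of A2 holding the acyl-metal hydride, to give the bis-ketone A3.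
- Merits: both ketones are made catalytically and with full atom economy, no amide or aryllithium is needed, and A3 arrives with one hydroxyl of each ketone ring already free.
- Weak points: each addition must be linear on an unactivated 1-alkene, where chelating aldehydes readily give the branched ketone too, and it must be linear twice. The second ortho substituent of A2 slows C–H insertion and favours decarbonylation. The metal hydride can also move the double bond along the chain. Diene A1 is no easier than 13: its terminal alkenes rule out an olefination–hydrogenation sequence, so two sp2–sp3 couplings would be needed on a biaryl that still has to be made.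
- Comparison: with assured linear selectivity this endgame would be about two steps shorter than steps 10 and 11 and would leave fewer ethers to cleave. The chosen plan sets against that a ketone synthesis with no regiochemical question and chains that grow from formyl groups already in the starting materials.

**Alternative 2:** The cut removes two bonds of ring B, so ring B is built onto ring A. 2,3-Dimethoxybuta-1,3-diene A5 would add across the alkyne of the arylpropiolate A4 in a [4+2] cycloaddition to give the cyclohexa-1,4-diene A6, which is then dehydrogenated to the arene.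
- Merits: the symmetric diene fixes the ortho relation of aryl and carbon substituent and the positions of both oxygens, so there is no regiochemical question and no organometallic biaryl formation.
- Weak points: ring B is an ordinary veratrole unit that can be bought as 4, so constructing it is wasted effort. Dienophile A4 is β-aryl-substituted and hindered by an ortho methoxyl, and the diene prefers its s-trans form, so forcing conditions and diene loss are likely. Diene A6 is a bis-enol ether prone to hydrolysis and needs a separate aromatization. Both carbon substituents emerge as esters and must be reduced to reach 13. Propiolate A4 itself needs an alkynylation and an oxidation.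
- Comparison: this road avoids the aryne regiochemistry altogether, which is a real advantage. The chosen plan answers with several fewer steps to 13 and the correct aldehyde oxidation level throughout.

**Alternative 3:** The cut takes the ring B–CH2 bond and the biaryl bond together. 4-Iodo-1,2-dimethoxybenzene A7, methyl 9-bromononanoate A8 and the ring A arylboronate A9 would combine under a palladium catalyst with a strained bicyclic alkene as transient mediator: ortho C–H palladation, alkylation by A8 at the ortho carbon, then Suzuki termination with A9 at the ipso carbon, giving the diester A10.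
- Merits: it is the most convergent of the four plans, and A10 is the dimethyl ester of 18, one amidation away from 19.
- Weak points: A7 has two free ortho positions, and only the meta methoxyl biases them, whereas clean mono-alkylation and release of the mediator normally rely on an existing ortho substituent. Double alkylation or retention of the mediator is a real risk. Boronate A9 is hindered and could couple with A7 before any alkylation. A9 must also be made separately with its chain already attached, so the two chains come from different chemistry.
- Comparison: if the ortho selectivity held, this road would be shorter and more convergent than the chosen one. The chosen plan sets against it a regiochemistry fixed electronically by the methoxyl next to the aryne, and two chains built simultaneously from 13 with one reagent.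

Key step: step 5

Assumption: 23 has no stereocenter and its biaryl axis is not configurationally stable, so the route sets no configuration; the alkene geometry formed in step 8 is erased in step 9.

## Route

Step 1
Reactants: 1 5-iodovanillin (4-hydroxy-3-iodo-5-methoxybenzaldehyde)
Product: 2 4-formyl-2-iodo-6-methoxyphenyl trifluoromethanesulfonate
Conditions: Tf2O, pyridine, CH2Cl2, 0 °C → rt
Reagents that add atoms: trifluoromethanesulfonic anhydride, O=S(=O)(OS(=O)(=O)C(F)(F)F)C(F)(F)F
Why: O-sulfonylation of a phenol; the hydroxyl flanked by iodine and methoxyl is acidic and reacts readily, while the aldehyde and the aryl iodide are inert to Tf2O and pyridine.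

Step 2
Reactants: 2 4-formyl-2-iodo-6-methoxyphenyl trifluoromethanesulfonate
Product: 3 4-(1,3-dioxolan-2-yl)-2-iodo-6-methoxyphenyl trifluoromethanesulfonate
Conditions: ethylene glycol, p-TsOH·H2O (cat.), toluene, reflux (Dean–Stark)
Reagents that add atoms: ethylene glycol, OCCO
Why: Acid-catalysed acetalization with azeotropic removal of water; the electron-poor aldehyde para to the triflate should give a stable dioxolane, and aryl triflate and aryl iodide tolerate catalytic sulfonic acid.

Step 3
Reactants: 4 2-bromo-4,5-dimethoxybenzaldehyde
Product: 5 2-(2-bromo-4,5-dimethoxyphenyl)-1,3-dioxolane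
Conditions: ethylene glycol, p-TsOH·H2O (cat.), toluene, reflux (Dean–Stark)
Reagents that add atoms: ethylene glycol, OCCO
Why: The same acetalization; it masks the aldehyde against the organomagnesium function that is generated next to it.

Step 4
Reactants: 5 2-(2-bromo-4,5-dimethoxyphenyl)-1,3-dioxolane
Product: 6 [2-(1,3-dioxolan-2-yl)-4,5-dimethoxyphenyl]magnesium bromide (titrated THF solution, used as such)
Conditions: Mg turnings, I2 (cat.), THF, 45 °C
Reagents that add atoms: magnesium, [Mg]
Why: Grignard formation by oxidative insertion of magnesium into the aryl bromide; the dioxolane is inert to the reagent and its oxygens help to solvate the magnesium.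

Step 5
Reactants: 3 4-(1,3-dioxolan-2-yl)-2-iodo-6-methoxyphenyl trifluoromethanesulfonate; 6 [2-(1,3-dioxolan-2-yl)-4,5-dimethoxyphenyl]magnesium bromide
Product: 11 4-(1,3-dioxolan-2-yl)-2-[2-(1,3-dioxolan-2-yl)-4,5-dimethoxyphenyl]-6-methoxyphenol, via magnesiated aryl triflate 7 (not isolated), via 3-methoxyaryne 8 (not isolated), via biaryl-magnesium bromide 9 (not isolated), via dimethyl boronate 10 (not isolated)
Conditions: 6 (2.5 equiv), THF, −78 °C; Me3SiCH2MgCl (1.2 equiv), −78 → 0 °C; B(OMe)3 (6 equiv), −78 °C → rt; 30% H2O2, 2 M NaOH, 0 °C; neutral work-up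
Reagents that add atoms: hydrogen peroxide, OO (the hydroxyl oxygen of 11); trimethyl borate, COB(OC)OC (boron and methoxyls of intermediate 10 only); (trimethylsilylmethyl)magnesium chloride, C[Si](C)(C)C[Mg]Cl (magnesium and chloride of intermediate 7 only)
Why: Three-component aryne difunctionalization: Me3SiCH2MgCl exchanges the iodine of 3 at low temperature to give the ortho-magnesiated triflate 7, which expels Mg(OTf)Cl and releases aryne 8, while the silylmethyl reagent itself is a poor aryne nucleophile and leaves the aryne to 6. The aryl Grignard reagent 6 adds to the strained triple bond at the carbon remote from the methoxyl, because the inductively withdrawing oxygen distorts the aryne so that this carbon is the more electrophilic one and the developing carbanion rests on the carbon next to oxygen, where it is also chelated by magnesium. The biaryl C–C bond therefore forms at the former iodine-bearing carbon and the aryl–magnesium bond of 9 sits at the former triflate-bearing carbon. B(OMe)3 turns 9 into boronate 10, and alkaline H2O2 induces the 1,2-shift of the aryl group from boron to oxygen, so the C–O bond of phenol 11 is made in the same flask. The closest known reaction type is the addition of aryl Grignard reagents to arynes released from ortho-iodoaryl sulfonates by iodine–magnesium exchange with electrophilic capture of the new aryl-magnesium, joined to the standard borate–peroxide hydroxylation of aryl Grignard reagents. No ring is closed and no stereocenter is formed. The selectivity required is regiochemical and is secured by the methoxyl beside the triple bond; the excess of 6 should suppress addition of 9 to a second aryne, and both dioxolanes are inert to the organomagnesium species and to basic peroxide.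

Step 6
Reactants: 11 4-(1,3-dioxolan-2-yl)-2-[2-(1,3-dioxolan-2-yl)-4,5-dimethoxyphenyl]-6-methoxyphenol
Product: 13 2',3',4,5-tetramethoxy[1,1'-biphenyl]-2,5'-dicarbaldehyde, via tetramethoxy bis-dioxolane 12 (not isolated)
Conditions: MeI, K2CO3, acetone, reflux; then 2 M HCl, THF, rt
Reagents that add atoms: iodomethane, CI; water, O
Why: Williamson O-methylation of the phenol followed by acid hydrolysis of the two electron-rich aryl dioxolanes, which cleave readily at room temperature; aryl methyl ethers are stable to both operations.

Step 7
Reactants: 14 8-bromooctanoic acid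
Product: 15 (7-carboxyheptyl)triphenylphosphonium bromide
Conditions: PPh3, MeCN, reflux
Reagents that add atoms: triphenylphosphine, c1ccc(cc1)P(c1ccccc1)c1ccccc1
Why: SN2 quaternization of triphenylphosphine by the primary bromide; the free acid does not interfere and the salt should crystallize.

Step 8
Reactants: 13 2',3',4,5-tetramethoxy[1,1'-biphenyl]-2,5'-dicarbaldehyde; 15 (7-carboxyheptyl)triphenylphosphonium bromide
Product: 17 9,9'-(2',3',4,5-tetramethoxy[1,1'-biphenyl]-2,5'-diyl)bis(non-8-enoic acid) (mixture of alkene isomers, mainly Z,Z expected), via carboxylate ylide 16 (not isolated)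
Conditions: 15 (2.6 equiv), NaN(SiMe3)2 (5.3 equiv), THF, 0 °C; then 13, −78 °C → rt; aq HCl work-up
Reagents that add atoms: sodium bis(trimethylsilyl)amide, C[Si](C)(C)[N-][Si](C)(C)C.[Na+] (sodium counter-ion of intermediate 16 only)
Why: Twofold Wittig olefination with a non-stabilized ylide carried as its carboxylate (two equivalents of base per phosphonium salt), a standard way to attach ω-carboxyalkyl chains to aldehydes; the diacid is separated from Ph3PO by extraction into aqueous base, and the alkene geometry is of no consequence.

Step 9
Reactants: 17 9,9'-(2',3',4,5-tetramethoxy[1,1'-biphenyl]-2,5'-diyl)bis(non-8-enoic acid)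
Product: 18 9,9'-(2',3',4,5-tetramethoxy[1,1'-biphenyl]-2,5'-diyl)dinonanoic acid
Conditions: H2 (1 atm), 10% Pd/C, EtOAc–MeOH, rt
Reagents that add atoms: none
Why: Heterogeneous catalytic hydrogenation of two styrene-type alkenes; the molecule holds no benzyl ether, halide or other reducible group.

Step 10
Reactants: 18 9,9'-(2',3',4,5-tetramethoxy[1,1'-biphenyl]-2,5'-diyl)dinonanoic acid
Product: 19 9,9'-(2',3',4,5-tetramethoxy[1,1'-biphenyl]-2,5'-diyl)bis(N-methoxy-N-methylnonanamide)
Conditions: CDI, CH2Cl2, rt; then MeNHOMe·HCl, rt
Reagents that add atoms: N,O-dimethylhydroxylamine hydrochloride, CNOC.Cl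
Why: Weinreb amide formation through the acyl imidazolides; the imidazole released serves as the base for the amine hydrochloride.

Step 11
Reactants: 19 9,9'-(2',3',4,5-tetramethoxy[1,1'-biphenyl]-2,5'-diyl)bis(N-methoxy-N-methylnonanamide); 20 1,3-dimethoxybenzene
Product: 22 9,9'-(2',3',4,5-tetramethoxy[1,1'-biphenyl]-2,5'-diyl)bis[1-(2,6-dimethoxyphenyl)nonan-1-one], via 2,6-dimethoxyphenyllithium 21 (not isolated)
Conditions: 20 (4 equiv), n-BuLi (3.8 equiv), THF, 0 °C → rt; then 19, −78 → 0 °C; sat. aq NH4Cl
Reagents that add atoms: n-butyllithium, [Li]CCCC (lithium of intermediate 21 only)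
Why: Directed ortho-lithiation of 20 at C2 between the two methoxyls, then Weinreb ketone synthesis; the chelated tetrahedral adduct prevents over-addition and places each acyl group on the carbon between the two oxygens, which Friedel–Crafts acylation cannot reach.

Step 12
Reactants: 22 9,9'-(2',3',4,5-tetramethoxy[1,1'-biphenyl]-2,5'-diyl)bis[1-(2,6-dimethoxyphenyl)nonan-1-one]
Product: 23 9,9'-(2',3',4,5-tetrahydroxy[1,1'-biphenyl]-2,5'-diyl)bis[1-(2,6-dihydroxyphenyl)nonan-1-one] (CNP0305015.0)
Conditions: BBr3 (16 equiv), CH2Cl2, −78 °C → rt; then H2O, 0 °C, work-up under argon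
Reagents that add atoms: none
Why: Lewis-acid cleavage of all eight aryl methyl ethers with BBr3; the ethers ortho to the ketones should cleave fastest through chelation and the veratrole-type ethers follow, and hydrolysis of the aryl borates releases the phenols while the saturated chains and aryl ketones are unaffected.

## Compound list

1 | 5-iodovanillin (4-hydroxy-3-iodo-5-methoxybenzaldehyde) | COc1cc(C=O)cc(I)c1O | starting material
2 | 4-formyl-2-iodo-6-methoxyphenyl trifluoromethanesulfonate | COc1cc(C=O)cc(I)c1OS(=O)(=O)C(F)(F)F | intermediate
3 | 4-(1,3-dioxolan-2-yl)-2-iodo-6-methoxyphenyl trifluoromethanesulfonate | COc1cc(C2OCCO2)cc(I)c1OS(=O)(=O)C(F)(F)F | intermediate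
4 | 2-bromo-4,5-dimethoxybenzaldehyde | COc1cc(Br)c(C=O)cc1OC | starting material
5 | 2-(2-bromo-4,5-dimethoxyphenyl)-1,3-dioxolane | COc1cc(Br)c(C2OCCO2)cc1OC | intermediate
6 | [2-(1,3-dioxolan-2-yl)-4,5-dimethoxyphenyl]magnesium bromide | COc1cc(C2OCCO2)c([Mg]Br)cc1OC | intermediate
7 | 2-(chloromagnesio)-4-(1,3-dioxolan-2-yl)-6-methoxyphenyl trifluoromethanesulfonate | COc1cc(C2OCCO2)cc([Mg]Cl)c1OS(=O)(=O)C(F)(F)F | intermediate (not isolated)
8 | 5-(1,3-dioxolan-2-yl)-3-methoxy-1,2-didehydrobenzene (3-methoxyaryne) | COC1=CC(C2OCCO2)=CC#C1 | intermediate (not isolated)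
9 | {4-(1,3-dioxolan-2-yl)-2-[2-(1,3-dioxolan-2-yl)-4,5-dimethoxyphenyl]-6-methoxyphenyl}magnesium bromide | COc1cc(C2OCCO2)cc(-c2cc(OC)c(OC)cc2C2OCCO2)c1[Mg]Br | intermediate (not isolated)
10 | dimethyl {4-(1,3-dioxolan-2-yl)-2-[2-(1,3-dioxolan-2-yl)-4,5-dimethoxyphenyl]-6-methoxyphenyl}boronate | COc1cc(C2OCCO2)cc(-c2cc(OC)c(OC)cc2C2OCCO2)c1B(OC)OC | intermediate (not isolated)
11 | 4-(1,3-dioxolan-2-yl)-2-[2-(1,3-dioxolan-2-yl)-4,5-dimethoxyphenyl]-6-methoxyphenol | COc1cc(C2OCCO2)cc(-c2cc(OC)c(OC)cc2C2OCCO2)c1O | intermediate
12 | 2,2'-(2',3',4,5-tetramethoxy[1,1'-biphenyl]-2,5'-diyl)bis(1,3-dioxolane) | COc1cc(C2OCCO2)cc(-c2cc(OC)c(OC)cc2C2OCCO2)c1OC | intermediate (not isolated)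
13 | 2',3',4,5-tetramethoxy[1,1'-biphenyl]-2,5'-dicarbaldehyde | COc1cc(C=O)cc(-c2cc(OC)c(OC)cc2C=O)c1OC | intermediate
14 | 8-bromooctanoic acid | OC(=O)CCCCCCCBr | starting material
15 | (7-carboxyheptyl)triphenylphosphonium bromide | OC(=O)CCCCCCC[P+](c1ccccc1)(c1ccccc1)c1ccccc1.[Br-] | intermediate
16 | sodium 8-(triphenyl-λ5-phosphanylidene)octanoate | [Na+].[O-]C(=O)CCCCCCC=P(c1ccccc1)(c1ccccc1)c1ccccc1 | intermediate (not isolated)
17 | 9,9'-(2',3',4,5-tetramethoxy[1,1'-biphenyl]-2,5'-diyl)bis(non-8-enoic acid), mixture of alkene isomers | OC(=O)CCCCCCC=Cc1cc(OC)c(OC)c(-c2cc(OC)c(OC)cc2C=CCCCCCCC(=O)O)c1 | intermediate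
18 | 9,9'-(2',3',4,5-tetramethoxy[1,1'-biphenyl]-2,5'-diyl)dinonanoic acid | OC(=O)CCCCCCCCc1cc(OC)c(OC)c(-c2cc(OC)c(OC)cc2CCCCCCCCC(=O)O)c1 | intermediate
19 | 9,9'-(2',3',4,5-tetramethoxy[1,1'-biphenyl]-2,5'-diyl)bis(N-methoxy-N-methylnonanamide) | CON(C)C(=O)CCCCCCCCc1cc(OC)c(OC)c(-c2cc(OC)c(OC)cc2CCCCCCCCC(=O)N(C)OC)c1 | intermediate
20 | 1,3-dimethoxybenzene | COc1cccc(OC)c1 | starting material
21 | 2,6-dimethoxyphenyllithium | [Li]c1c(OC)cccc1OC | intermediate (not isolated)
22 | 9,9'-(2',3',4,5-tetramethoxy[1,1'-biphenyl]-2,5'-diyl)bis[1-(2,6-dimethoxyphenyl)nonan-1-one] | COc1cccc(OC)c1C(=O)CCCCCCCCc1cc(OC)c(OC)c(-c2cc(OC)c(OC)cc2CCCCCCCCC(=O)c2c(OC)cccc2OC)c1 | intermediate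
23 | 9,9'-(2',3',4,5-tetrahydroxy[1,1'-biphenyl]-2,5'-diyl)bis[1-(2,6-dihydroxyphenyl)nonan-1-one] (CNP0305015.0) | O=C(CCCCCCCCc1cc(O)c(O)c(-c2cc(O)c(O)cc2CCCCCCCCC(=O)c2c(O)cccc2O)c1)c1c(O)cccc1O | target

## Step count and risks

Total step count: 12. Longest linear sequence: 9 steps (steps 1, 2, 5, 6, 8, 9, 10, 11, 12 from 1; the branch from 4 through steps 3 and 4 is equally long).

**Step 5 (key step).**
- The aryne may be consumed by the biaryl-magnesium product (oligoarylation) or by the exchange reagent instead of by 6.
- The triflyl group of the magnesiated triflate may migrate to carbon (anionic thia-Fries rearrangement) in competition with elimination.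
- The addition may lose regioselectivity.
- The hindered, doubly ortho-substituted aryl-magnesium may be borylated incompletely, so that protonation at work-up gives a biaryl without the hydroxyl.
- Fallback, setting out from 1 and 5 and returning at 13: 1 is O-methylated (MeI, K2CO3, DMF) to 3-iodo-4,5-dimethoxybenzaldehyde F1. Compound 5 is converted by bromine–lithium exchange (n-BuLi, THF, −78 °C), B(Oi-Pr)3 and acidic work-up into (2-formyl-4,5-dimethoxyphenyl)boronic acid F2. Suzuki–Miyaura coupling of F1 with F2 (Pd(PPh3)4, K2CO3, dioxane–water, 90 °C) gives dialdehyde 13 directly.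

**Step 8.**
- The doubly charged carboxylate ylide is poorly soluble, and the ring B aldehyde next to the biaryl bond is hindered, so the second olefination may stall at the mono-alkene.
- Fallback, setting out from 15 and 13 and returning at 19: 15 is esterified (MeOH, HCl cat.) to (8-methoxy-8-oxooctyl)triphenylphosphonium bromide F3. Its soluble ylide (NaN(SiMe3)2, THF, −78 °C) is condensed with 13 to dimethyl 9,9'-(2',3',4,5-tetramethoxy[1,1'-biphenyl]-2,5'-diyl)bis(non-8-enoate) F4. Hydrogenation (H2, Pd/C) gives dimethyl 9,9'-(2',3',4,5-tetramethoxy[1,1'-biphenyl]-2,5'-diyl)dinonanoate F5, the compound labelled A10 above. Direct amidation (MeNHOMe·HCl, i-PrMgCl, THF, −20 °C) then gives 19.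

**Step 11.**
- The hindered, basic aryllithium may deprotonate the amide at the α-carbon or cleave the N–O bond by elimination instead of adding, leaving one or both amides unconverted.
- Fallback, setting out from 19 and returning at 22: 19 is reduced (i-Bu2AlH, THF, −78 °C) to 9,9'-(2',3',4,5-tetramethoxy[1,1'-biphenyl]-2,5'-diyl)dinonanal F6. The less demanding addition of 21 to the two aldehydes gives 9,9'-(2',3',4,5-tetramethoxy[1,1'-biphenyl]-2,5'-diyl)bis[1-(2,6-dimethoxyphenyl)nonan-1-ol] F7 as a mixture of diastereomers. Oxidation with Dess–Martin periodinane gives 22.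

**Step 12.**
- Cleavage of eight ethers in one operation may be incomplete or uneven, giving partly methylated phenols that are hard to separate.
- The freed catechols may oxidize during a long reaction and work-up.
- Fallback, setting out from 19 and returning at 23: the ketone rings are carried with acid-labile masks. The amide 19 is treated with 2,6-bis(methoxymethoxy)phenyllithium F8 (from commercial 1,3-bis(methoxymethoxy)benzene and n-BuLi, THF, 0 °C) to give 9,9'-(2',3',4,5-tetramethoxy[1,1'-biphenyl]-2,5'-diyl)bis{1-[2,6-bis(methoxymethoxy)phenyl]nonan-1-one} F9. Dilute HCl in MeOH removes the four acetal ethers to give 9,9'-(2',3',4,5-tetramethoxy[1,1'-biphenyl]-2,5'-diyl)bis[1-(2,6-dihydroxyphenyl)nonan-1-one] F10. BBr3 then has only the four veratrole-type methyl ethers to cleave on the way to 23.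

## Further compounds

F1 | step 5 | 3-iodo-4,5-dimethoxybenzaldehyde | COc1cc(C=O)cc(I)c1OC
F2 | step 5 | (2-formyl-4,5-dimethoxyphenyl)boronic acid | COc1cc(B(O)O)c(C=O)cc1OC
F3 | step 8 | (8-methoxy-8-oxooctyl)triphenylphosphonium bromide | COC(=O)CCCCCCC[P+](c1ccccc1)(c1ccccc1)c1ccccc1.[Br-]
F4 | step 8 | dimethyl 9,9'-(2',3',4,5-tetramethoxy[1,1'-biphenyl]-2,5'-diyl)bis(non-8-enoate), mixture of alkene isomers | COC(=O)CCCCCCC=Cc1cc(OC)c(OC)c(-c2cc(OC)c(OC)cc2C=CCCCCCCC(=O)OC)c1
F5 | step 8 | dimethyl 9,9'-(2',3',4,5-tetramethoxy[1,1'-biphenyl]-2,5'-diyl)dinonanoate | COC(=O)CCCCCCCCc1cc(OC)c(OC)c(-c2cc(OC)c(OC)cc2CCCCCCCCC(=O)OC)c1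
F6 | step 11 | 9,9'-(2',3',4,5-tetramethoxy[1,1'-biphenyl]-2,5'-diyl)dinonanal | O=CCCCCCCCCc1cc(OC)c(OC)c(-c2cc(OC)c(OC)cc2CCCCCCCCC=O)c1
F7 | step 11 | 9,9'-(2',3',4,5-tetramethoxy[1,1'-biphenyl]-2,5'-diyl)bis[1-(2,6-dimethoxyphenyl)nonan-1-ol], mixture of diastereomers | COc1cccc(OC)c1C(O)CCCCCCCCc1cc(OC)c(OC)c(-c2cc(OC)c(OC)cc2CCCCCCCCC(O)c2c(OC)cccc2OC)c1
F8 | step 12 | 2,6-bis(methoxymethoxy)phenyllithium | [Li]c1c(OCOC)cccc1OCOC
F9 | step 12 | 9,9'-(2',3',4,5-tetramethoxy[1,1'-biphenyl]-2,5'-diyl)bis{1-[2,6-bis(methoxymethoxy)phenyl]nonan-1-one} | COCOc1cccc(OCOC)c1C(=O)CCCCCCCCc1cc(OC)c(OC)c(-c2cc(OC)c(OC)cc2CCCCCCCCC(=O)c2c(OCOC)cccc2OCOC)c1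
F10 | step 12 | 9,9'-(2',3',4,5-tetramethoxy[1,1'-biphenyl]-2,5'-diyl)bis[1-(2,6-dihydroxyphenyl)nonan-1-one] | COc1cc(CCCCCCCCC(=O)c2c(O)cccc2O)cc(-c2cc(OC)c(OC)cc2CCCCCCCCC(=O)c2c(O)cccc2O)c1OC
A1 | alternative 1 | 2',3',4,5-tetramethoxy-2,5'-di(oct-7-en-1-yl)-1,1'-biphenyl | C=CCCCCCCc1cc(OC)c(OC)c(-c2cc(OC)c(OC)cc2CCCCCCC=C)c1
A2 | alternative 1 | 2-hydroxy-6-methoxybenzaldehyde | COc1cccc(O)c1C=O
A3 | alternative 1 | 9,9'-(2',3',4,5-tetramethoxy[1,1'-biphenyl]-2,5'-diyl)bis[1-(2-hydroxy-6-methoxyphenyl)nonan-1-one] | COc1cccc(O)c1C(=O)CCCCCCCCc1cc(OC)c(OC)c(-c2cc(OC)c(OC)cc2CCCCCCCCC(=O)c2c(O)cccc2OC)c1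
A4 | alternative 2 | methyl 3,4-dimethoxy-5-(3-methoxy-3-oxoprop-1-yn-1-yl)benzoate | COC(=O)C#Cc1cc(C(=O)OC)cc(OC)c1OC
A5 | alternative 2 | 2,3-dimethoxybuta-1,3-diene | COC(=C)C(=C)OC
A6 | alternative 2 | methyl 2-[2,3-dimethoxy-5-(methoxycarbonyl)phenyl]-4,5-dimethoxycyclohexa-1,4-diene-1-carboxylate | COC(=O)C1=C(c2cc(C(=O)OC)cc(OC)c2OC)CC(OC)=C(OC)C1
A7 | alternative 3 | 4-iodo-1,2-dimethoxybenzene | COc1ccc(I)cc1OC
A8 | alternative 3 | methyl 9-bromononanoate | COC(=O)CCCCCCCCBr
A9 | alternative 3 | methyl 9-[3,4-dimethoxy-5-(4,4,5,5-tetramethyl-1,3,2-dioxaborolan-2-yl)phenyl]nonanoate | COC(=O)CCCCCCCCc1cc(OC)c(OC)c(B2OC(C)(C)C(C)(C)O2)c1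
A10 | alternative 3 | dimethyl 9,9'-(2',3',4,5-tetramethoxy[1,1'-biphenyl]-2,5'-diyl)dinonanoate | COC(=O)CCCCCCCCc1cc(OC)c(OC)c(-c2cc(OC)c(OC)cc2CCCCCCCCC(=O)OC)c1
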